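**Retrosynthetic overview**

1. The C8 angelate is removed. A retro-Cope then re-forms C2–C3 and cuts C5–C10, because the C10 (Z)-acetoxyvinyl / C5 isopropenyl pair on the cyclohexane is a 1,5-diene. This leads back to a (1(10)E,4E)-2R,9-diacetoxy-8-O-MOM-germacra-1(10),4,11(13)-trien-12,6-olide.
2. The germacranolide is cut at the ring-fusion bond C6–C7. This gives the C6 enal and a C13 allylic bromide whose carboxyl carbon C12 is parked on O9 as a 5,6-dihydropyran-2-one.
3. Enabling feature: the array O6–C6–C7–C11(=C13H2)–C12(=O) of the α-methylene-γ-butyrolactone ring is the adduct of a 2-carboxyallyl metal to an aldehyde. O9 stands 1,3 to C7, so the ring O9–C9–C8–C7=C11–C12 can hold C8 trans to C13 and pass C12 on to O6 after the C–C bond has formed.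
4. The pyranone comes from ring-closing metathesis of the O9 2-(bromomethyl)acrylate of a syn alkoxyallylboration adduct (C8, C9). The enal comes from geraniol (C6–C1, C15) by cleavage, proline aminoxylation (C2) and Wittig olefination (C10, C14, C9).
5. Ring order: the temporary pyranone is formed first. The ten-membered carbocycle and the γ-lactone follow in the key step, which opens the pyranone. The cyclohexane is formed last by Cope contraction of the ten-membered ring.

Key step: step 13

Remark: the germacrane numbering of the target (C1–C15) is used for all intermediates. C2 is the acetoxy-bearing vinyl carbon, C13 is the exocyclic methylene carbon, and C6–C7 is the lactone ring fusion.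

**Step 1**
Reactants: 1 geraniol
Product: 2 geranyl tert-butyldimethylsilyl ether
Conditions: TBSCl, imidazole, CH2Cl2, 0 °C to rt
Reagents that add atoms: tert-butyldimethylsilyl chloride, CC(C)(C)[Si](C)(C)Cl
Why: Routine silyl ether protection of the primary allylic alcohol (future C6–O) that leaves the E alkene (future C4=C5) untouched.

**Step 2**
Reactants: 2 geranyl tert-butyldimethylsilyl ether
Product: 3 6,7-epoxygeranyl tert-butyldimethylsilyl ether (racemic at the epoxide CH)
Conditions: mCPBA (1.0 equiv), NaHCO3, CH2Cl2, −20 to 0 °C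
Reagents that add atoms: 3-chloroperoxybenzoic acid, O=C(OO)c1cccc(Cl)c1
Why: Prilezhaev epoxidation should prefer the remote, more electron-rich trisubstituted alkene over the one deactivated by the allylic oxygen, and the new stereocentre is destroyed in step 3.

**Step 3**
Reactants: 3 6,7-epoxygeranyl tert-butyldimethylsilyl ether
Product: 4 (E)-6-(tert-butyldimethylsilyloxy)-4-methylhex-4-enal
Conditions: H5IO6, THF–Et2O, 0 °C
Reagents that add atoms: none
Why: Periodic acid hydrolyses the epoxide and cleaves the glycol (Malaprade-type cleavage) to the C1 aldehyde, with retention of the E alkene and of the silyl ether at low temperature.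

**Step 4**
Reactants: 4 (E)-6-(tert-butyldimethylsilyloxy)-4-methylhex-4-enal; 5 nitrosobenzene; 6 2-(triphenylphosphoranylidene)propanal
Product: 8 (2E,4R,6E)-4-(anilinooxy)-8-(tert-butyldimethylsilyloxy)-2,6-dimethylocta-2,6-dienal, via aminoxy aldehyde 7 (not isolated)
Conditions: 5, L-proline (20 mol %), CHCl3, 4 °C; then 6, CH2Cl2, 0 °C to rt
Reagents that add atoms: nitrosobenzene 5, O=Nc1ccccc1; 2-(triphenylphosphoranylidene)propanal 6, CC(C=O)=P(c1ccccc1)(c1ccccc1)c1ccccc1
Why: The proline-catalysed enamine α-aminoxylation (O-selective nitroso aldol) sets C2 as R through the hydrogen-bonded enamine transition state of L-proline, and the labile product is trapped at once by an E-selective Wittig olefination with the stabilised ylide, which installs C10, C14 and C9.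

**Step 5**
Reactants: 8 (2E,4R,6E)-4-(anilinooxy)-8-(tert-butyldimethylsilyloxy)-2,6-dimethylocta-2,6-dienal
Product: 9 (2E,4R,6E)-8-(tert-butyldimethylsilyloxy)-4-hydroxy-2,6-dimethylocta-2,6-dienal
Conditions: Cu(OAc)2 (30 mol %), EtOH, rt
Reagents that add atoms: none
Why: The copper-catalysed N–O bond cleavage that is standard for aminoxylation products frees the C2 hydroxyl without touching the enal, the alkenes or the C2 configuration.

**Step 6**
Reactants: 9 (2E,4R,6E)-8-(tert-butyldimethylsilyloxy)-4-hydroxy-2,6-dimethylocta-2,6-dienal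
Product: 10 (2E,4R,6E)-4-acetoxy-8-(tert-butyldimethylsilyloxy)-2,6-dimethylocta-2,6-dienal
Conditions: Ac2O, pyridine, DMAP (cat.), CH2Cl2, 0 °C
Reagents that add atoms: acetic anhydride, CC(=O)OC(C)=O
Why: DMAP-catalysed acetylation puts the final C2 acetate in place early, where it also serves as the protecting group for all later steps.

**Step 7**
Reactants: 11 allyl alcohol
Product: 12 allyl methoxymethyl ether
Conditions: MOMCl, i-Pr2NEt, CH2Cl2, 0 °C to rt
Reagents that add atoms: chloromethyl methyl ether, COCCl
Why: Simple O-alkylation (acetal ether formation) gives the precursor of the γ-alkoxyallyl reagent.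

**Step 8**
Reactants: 10 (2E,4R,6E)-4-acetoxy-8-(tert-butyldimethylsilyloxy)-2,6-dimethylocta-2,6-dienal; 12 allyl methoxymethyl ether; 13 (−)-B-methoxydiisopinocampheylborane
Product: 15 (3R,4R,5E,7R,9E)-7-acetoxy-11-(tert-butyldimethylsilyloxy)-3-(methoxymethoxy)-5,9-dimethylundeca-1,5,9-trien-4-ol, via allylborane 14 (not isolated)
Conditions: 12, s-BuLi, THF, −78 °C; 13; BF3·OEt2; 10, −78 °C; then 30% H2O2, pH 7 buffer, MeOH, 0 °C
Reagents that add atoms: allyl methoxymethyl ether 12, C=CCOCOC
Why: In this Brown-type asymmetric (Z)-γ-alkoxyallylboration the closed chair transition state turns the Z geometry into the syn C8/C9 relationship, the isopinocampheyl groups derived from (+)-α-pinene direct attack to the Si face of the aldehyde (8R,9R), and the reagent adds 1,2 and leaves the acetate alone.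

**Step 9**
Reactants: 15 (3R,4R,5E,7R,9E)-7-acetoxy-11-(tert-butyldimethylsilyloxy)-3-(methoxymethoxy)-5,9-dimethylundeca-1,5,9-trien-4-ol; 16 2-(bromomethyl)acrylic acid
Product: 18 O9 2-(bromomethyl)acrylate of 15, via acid chloride 17 (not isolated)
Conditions: 16, 1-chloro-N,N,2-trimethylprop-1-en-1-amine, CH2Cl2, 0 °C; then 15, 2,6-lutidine, −20 °C to rt
Reagents that add atoms: 2-(bromomethyl)acrylic acid 16, C=C(CBr)C(=O)O
Why: In this acylation of the secondary alcohol with an acid chloride made under neutral conditions, the hindered and poorly nucleophilic base should scavenge HCl without quaternisation by the allylic bromide.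

**Step 10**
Reactants: 18 O9 2-(bromomethyl)acrylate of 15
Product: 19 (5R,6R)-6-[(2E,4R,6E)-4-acetoxy-8-(tert-butyldimethylsilyloxy)-6-methylocta-2,6-dien-2-yl]-3-(bromomethyl)-5-(methoxymethoxy)-5,6-dihydro-2H-pyran-2-one
Conditions: second-generation Hoveyda–Grubbs catalyst (10 mol %), toluene, 5 mM, 80 °C
Reagents that add atoms: none
Why: Ring-closing metathesis of a homoallylic 2-substituted acrylate starts at the only monosubstituted alkene and closes the six-membered lactone at C7=C11, while the two trisubstituted alkenes stay inert and the ring fixes C8 cis to C12.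

**Step 11**
Reactants: 19 (5R,6R)-6-[(2E,4R,6E)-4-acetoxy-8-(tert-butyldimethylsilyloxy)-6-methylocta-2,6-dien-2-yl]-3-(bromomethyl)-5-(methoxymethoxy)-5,6-dihydro-2H-pyran-2-one
Product: 20 the corresponding C6 allylic alcohol (8-hydroxy side chain)
Conditions: aq. HF, MeCN, 0 °C
Reagents that add atoms: none
Why: Amine-free fluoride desilylation removes the primary allylic silyl ether quickly, while the allylic bromide, the acetal ether, the acetate and the lactone survive.

**Step 12**
Reactants: 20 C6 allylic alcohol
Product: 21 (5R,6R)-6-[(2E,4R,6E)-4-acetoxy-6-methyl-8-oxoocta-2,6-dien-2-yl]-3-(bromomethyl)-5-(methoxymethoxy)-5,6-dihydro-2H-pyran-2-one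
Conditions: MnO2, CH2Cl2, rt
Reagents that add atoms: none
Why: Neutral MnO2 allylic oxidation gives the E enal (C6) without affecting the bromide or isomerising C4=C5.

**Step 13**
Reactants: 21 (5R,6R)-6-[(2E,4R,6E)-4-acetoxy-6-methyl-8-oxoocta-2,6-dien-2-yl]-3-(bromomethyl)-5-(methoxymethoxy)-5,6-dihydro-2H-pyran-2-one
Product: 24 (1(10)E,4E,2R,6R,7S,8R,9R)-2-acetoxy-9-hydroxy-8-(methoxymethoxy)germacra-1(10),4,11(13)-trien-12,6-olide, via allylchromium species 22 (not isolated), via bridged hydroxy lactone 23 (not isolated)
Conditions: CrCl2 (10 equiv), DMF–THF, 25 °C, syringe-pump addition to 2 mM; aq. NH4Cl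
Reagents that add atoms: none
Why: Divalent chromium reduces the C13–Br bond to the allylchromium species 22, which adds through its γ-carbon C7 to the chromium-bound aldehyde C6 in a closed Zimmerman–Traxler transition state, the closest known reaction type being the intramolecular Nozaki–Hiyama–Kishi allylation of 2-(bromomethyl)acrylate or bromomethyl-butenolide donors that delivers carbocycle-fused α-methylene lactones. This closes the ten-membered carbocycle (10-exo-trig at the carbonyl group) and shifts the alkene to C11=C13, after which the C6 alkoxide of 23, which stands axial over the pyranone, adds 5-exo-trig to C12 and the dioxabicyclo[3.2.1]octane-type tetrahedral intermediate expels O9, so that the γ-lactone closes while the temporary six-membered lactone opens. C7 is controlled by C9, because the aldehyde hangs on C10 and only attack on the face of C7 cis to C10 (half-chair with C10 axial and the C8 ether equatorial) brings C5 and C10 to the roughly 3 Å that an E,E-cyclodeca-1,5-diene demands. C6 is controlled by the ring-locked alkene geometry, since C8 is held trans to C13 as in an E-crotyl metal, so that with C5 equatorial in the chair the anti adduct and hence the trans-fused 6,12-lactone should form, whereas an open-chain ester of tiglate-like geometry would lead into the cis series. The step needs γ- over α-attack, ring closure over oligomerisation, and survival of the C8–O and C2–O bonds, which are secured by the closed transition state, by slow addition at high dilution, by the poor leaving-group ability of an acetal ether that lies near the nodal plane of the allyl system, and by the inertness of allylic acetates to CrCl2 in the absence of nickel or palladium. The acyl shift is driven by the greater stability of the five-membered lactone and by relief of the 1,3-bridge across the macrocycle.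

**Step 14**
Reactants: 24 (1(10)E,4E,2R,6R,7S,8R,9R)-2-acetoxy-9-hydroxy-8-(methoxymethoxy)germacra-1(10),4,11(13)-trien-12,6-olide
Product: 25 the 2,9-diacetate of 24
Conditions: Ac2O, pyridine, DMAP (cat.), CH2Cl2, 0 °C to rt
Reagents that add atoms: acetic anhydride, CC(=O)OC(C)=O
Why: Standard acetylation of the liberated allylic C9 hydroxyl installs the second final acetate under conditions that are routine for α-methylene lactones.

**Step 15**
Reactants: 25 2,9-diacetoxy-8-(methoxymethoxy)germacranolide
Product: 26 (5S,6R,7S,8R,9R,10S)-9-acetoxy-10-[(Z)-2-acetoxyvinyl]-5-isopropenyl-8-(methoxymethoxy)elemanolide (the target with a MOM ether at O8)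
Conditions: toluene (degassed), BHT, sealed tube, 150–170 °C
Reagents that add atoms: none
Why: This thermal Cope rearrangement (the presumed biogenetic germacranolide-to-elemanolide change) runs through the chair transition state of the conformer that keeps O6, C11, O8 and O9 equatorial on the nascent cyclohexane, where the two E alkenes place C14 and H5 axial and anti and so set C10 (quaternary) and C5 with trans-diequatorial vinyl and isopropenyl groups, the 2R acetate is forced axial and therefore emerges as the Z enol acetate, and conjugation of that oxygen with C1=C2 together with relief of medium-ring strain pulls the equilibrium to 26.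

**Step 16**
Reactants: 26 MOM-protected elemanolide
Product: 28 8-hydroxy elemanolide (the target lacking the angeloyl group), via bromomethyl ether 27 (not isolated)
Conditions: Me2BBr, CH2Cl2, −78 °C; then THF–aq. NaHCO3
Reagents that add atoms: none
Why: Low-temperature bromoborane cleavage of the acetal ether is selective for the most Lewis-basic acetal oxygen and should spare the enol acetate, the acetate, the lactone and the 1,1-disubstituted alkenes, with C8 untouched.

**Step 17**
Reactants: 28 8-hydroxy elemanolide; 29 angelic acid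
Product: 31 target compound CNP0582479.1, via mixed anhydride 30 (not isolated)
Conditions: 29, 2,4,6-trichlorobenzoyl chloride, Et3N, toluene, rt; then 28, 80 °C
Reagents that add atoms: angelic acid 29, C/C=C(/C)C(=O)O
Why: Yamaguchi-type mixed-anhydride esterification run without a nucleophilic catalyst is the established way to acylate hindered secondary alcohols with angelic acid without Z-to-E isomerisation to the tiglate, and the equatorial C8 hydroxyl is the only free one.

**Compound list**

1 | geraniol | CC(C)=CCC/C(C)=C/CO | starting material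
2 | geranyl tert-butyldimethylsilyl ether | CC(C)=CCC/C(C)=C/CO[Si](C)(C)C(C)(C)C | intermediate
3 | 6,7-epoxygeranyl tert-butyldimethylsilyl ether (racemic epoxide) | CC1(C)OC1CC/C(C)=C/CO[Si](C)(C)C(C)(C)C | intermediate
4 | (E)-6-(tert-butyldimethylsilyloxy)-4-methylhex-4-enal | O=CCC/C(C)=C/CO[Si](C)(C)C(C)(C)C | intermediate
5 | nitrosobenzene | O=Nc1ccccc1 | starting material
6 | 2-(triphenylphosphoranylidene)propanal | CC(C=O)=P(c1ccccc1)(c1ccccc1)c1ccccc1 | starting material
7 | (R,E)-2-(anilinooxy)-6-(tert-butyldimethylsilyloxy)-4-methylhex-4-enal | O=C[C@H](ONc1ccccc1)C/C(C)=C/CO[Si](C)(C)C(C)(C)C | intermediate (not isolated)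
8 | (2E,4R,6E)-4-(anilinooxy)-8-(tert-butyldimethylsilyloxy)-2,6-dimethylocta-2,6-dienal | O=C/C(C)=C/[C@H](ONc1ccccc1)C/C(C)=C/CO[Si](C)(C)C(C)(C)C | intermediate
9 | (2E,4R,6E)-8-(tert-butyldimethylsilyloxy)-4-hydroxy-2,6-dimethylocta-2,6-dienal | O=C/C(C)=C/[C@H](O)C/C(C)=C/CO[Si](C)(C)C(C)(C)C | intermediate
10 | (2E,4R,6E)-4-acetoxy-8-(tert-butyldimethylsilyloxy)-2,6-dimethylocta-2,6-dienal | O=C/C(C)=C/[C@H](OC(C)=O)C/C(C)=C/CO[Si](C)(C)C(C)(C)C | intermediate
11 | allyl alcohol | C=CCO | starting material
12 | allyl methoxymethyl ether | C=CCOCOC | intermediate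
13 | (−)-B-methoxydiisopinocampheylborane (from (+)-α-pinene) | COB([C@@H]1C[C@@H]2C[C@H]([C@H]1C)C2(C)C)[C@@H]1C[C@@H]2C[C@H]([C@H]1C)C2(C)C | starting material
14 | [(Z)-3-(methoxymethoxy)allyl]diisopinocampheylborane | COCO/C=C\CB([C@@H]1C[C@@H]2C[C@H]([C@H]1C)C2(C)C)[C@@H]1C[C@@H]2C[C@H]([C@H]1C)C2(C)C | intermediate (not isolated)
15 | (3R,4R,5E,7R,9E)-7-acetoxy-11-(tert-butyldimethylsilyloxy)-3-(methoxymethoxy)-5,9-dimethylundeca-1,5,9-trien-4-ol (C8/C9 syn) | C=C[C@@H](OCOC)[C@H](O)/C(C)=C/[C@H](OC(C)=O)C/C(C)=C/CO[Si](C)(C)C(C)(C)C | intermediate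
16 | 2-(bromomethyl)acrylic acid | C=C(CBr)C(=O)O | starting material
17 | 2-(bromomethyl)acryloyl chloride | C=C(CBr)C(=O)Cl | intermediate (not isolated)
18 | O9 2-(bromomethyl)acrylate of 15 | C=C[C@@H](OCOC)[C@H](OC(=O)C(=C)CBr)/C(C)=C/[C@H](OC(C)=O)C/C(C)=C/CO[Si](C)(C)C(C)(C)C | intermediate
19 | (5R,6R)-6-[(2E,4R,6E)-4-acetoxy-8-(tert-butyldimethylsilyloxy)-6-methylocta-2,6-dien-2-yl]-3-(bromomethyl)-5-(methoxymethoxy)-5,6-dihydro-2H-pyran-2-one | BrCC1=C[C@@H](OCOC)[C@H](OC1=O)/C(C)=C/[C@H](OC(C)=O)C/C(C)=C/CO[Si](C)(C)C(C)(C)C | intermediate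
20 | C6 allylic alcohol derived from 19 | BrCC1=C[C@@H](OCOC)[C@H](OC1=O)/C(C)=C/[C@H](OC(C)=O)C/C(C)=C/CO | intermediate
21 | C6 enal, cyclisation precursor | BrCC1=C[C@@H](OCOC)[C@H](OC1=O)/C(C)=C/[C@H](OC(C)=O)C/C(C)=C/C=O | intermediate
22 | allylchromium dichloride derived from 21 | Cl[Cr](Cl)CC1=C[C@@H](OCOC)[C@H](OC1=O)/C(C)=C/[C@H](OC(C)=O)C/C(C)=C/C=O | intermediate (not isolated)
23 | bridged 6-hydroxy-germacra-1(10),4,11(13)-trien-12,9-olide (formed as its chromium alkoxide; C6, O8 and C10 all cis on the δ-lactone) | C=C1C(=O)O[C@@H]2/C(C)=C/[C@H](OC(C)=O)C/C(C)=C/[C@@H](O)[C@H]1[C@H]2OCOC | intermediate (not isolated)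
24 | (1(10)E,4E,2R,6R,7S,8R,9R)-2-acetoxy-9-hydroxy-8-(methoxymethoxy)germacra-1(10),4,11(13)-trien-12,6-olide | C1/C(C)=C/[C@H]2OC(=O)C(=C)[C@@H]2[C@@H](OCOC)[C@H](O)/C(C)=C/[C@@H]1OC(C)=O | intermediate
25 | 2,9-diacetate of 24 | C1/C(C)=C/[C@H]2OC(=O)C(=C)[C@@H]2[C@@H](OCOC)[C@H](OC(C)=O)/C(C)=C/[C@@H]1OC(C)=O | intermediate
26 | (5S,6R,7S,8R,9R,10S)-elemanolide with 8-O-MOM, 9-OAc and a (Z)-enol acetate | C=C1C(=O)O[C@H]2[C@H]1[C@@H](OCOC)[C@H](OC(C)=O)[C@@](C)(/C=C\OC(C)=O)[C@@H]2C(=C)C | intermediate
27 | 8-O-bromomethyl ether of 28 | C=C1C(=O)O[C@H]2[C@H]1[C@@H](OCBr)[C@H](OC(C)=O)[C@@](C)(/C=C\OC(C)=O)[C@@H]2C(=C)C | intermediate (not isolated)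
28 | 8-hydroxy elemanolide | C=C1C(=O)O[C@H]2[C@H]1[C@@H](O)[C@H](OC(C)=O)[C@@](C)(/C=C\OC(C)=O)[C@@H]2C(=C)C | intermediate
29 | angelic acid, (Z)-2-methylbut-2-enoic acid | C/C=C(/C)C(=O)O | starting material
30 | angelic 2,4,6-trichlorobenzoic anhydride | C/C=C(/C)C(=O)OC(=O)c1c(Cl)cc(Cl)cc1Cl | intermediate (not isolated)
31 | CNP0582479.1 | C=C1C(=O)O[C@H]2[C@H]1[C@@H](OC(=O)/C(C)=C\C)[C@H](OC(C)=O)[C@@](C)(/C=C\OC(C)=O)[C@@H]2C(=C)C | target

**Step count**

Total step count: 17.
Longest linear sequence: 16 (steps 1–6 and 8–17, from geraniol).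

**Steps most likely to fail**

**Step 13.** Several processes may interfere:
- Oligomerisation may outrun the bridged ten-membered closure.
- Addition may proceed through the transition state with C5 axial, which would cost the control at C6.
- The allylchromium species may lose the C8 alkoxy group by reductive 1,4-elimination.

The fallback replaces the reductive in situ metalation by an isolable, configurationally fixed allylboron reagent. It sets out from 20. Palladium-catalysed borylation of the allylic bromide (B2pin2, Pd2(dba)3, toluene, 50 °C) should give the allylboronate alcohol F1. MnO2 oxidation should then give the allylboronate enal F2. Heating F2 at high dilution (toluene, 80–110 °C, Sc(OTf)3 if needed) should close C6–C7 by intramolecular allylboration through the same ring-locked chair, free of reducing metal salts. Hydrolysis of the borate and the same δ-to-γ acyl shift bring the route back at 24.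

**Step 15.** Several processes may interfere:
- The equilibrium may stop short of completion.
- Leakage through a boat transition state may erode the C5/C10 configuration and the Z geometry.
- Acetic acid may be lost thermally.
- The methylene lactone may polymerise.

The fallback is a metal-templated rearrangement at room temperature. It sets out from 25. One equivalent of PdCl2(PhCN)2 in CH2Cl2 should bind the cyclodeca-1,5-diene, and divalent palladium should induce the cyclisation-triggered [3,3] shift. The divinylcyclohexane product is then held as the palladium dichloride chelate F3, which acts as the thermodynamic sink. Treatment with pyridine releases the ligand and returns the route at 26.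

**Step 10.** Ring closure onto the electron-poor 1,1-disubstituted acrylate may be sluggish, the catalyst may decay, and the allylic bromide may be lost at 80 °C. The fallback builds the ring first and adds C13 afterwards. It sets out from 15.
- Acryloyl chloride and i-Pr2NEt should give the acrylate F4.
- Ring-closing metathesis to a disubstituted alkene (second-generation Grubbs catalyst, CH2Cl2, reflux) should give the unsubstituted dihydropyranone F5.
- Morita–Baylis–Hillman hydroxymethylation (aq. formaldehyde, PBu3, THF) should give the 3-(hydroxymethyl) lactone F6.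
- Appel bromination (CBr4, PPh3) brings the route back at 19.

**Further compounds**

F1 | step 13 | allylboronate alcohol (pinacol boronate at C13, C6 alcohol) | CC1(C)OB(CC2=C[C@@H](OCOC)[C@H](OC2=O)/C(C)=C/[C@H](OC(C)=O)C/C(C)=C/CO)OC1(C)C
F2 | step 13 | allylboronate enal (pinacol boronate at C13, C6 aldehyde) | CC1(C)OB(CC2=C[C@@H](OCOC)[C@H](OC2=O)/C(C)=C/[C@H](OC(C)=O)C/C(C)=C/C=O)OC1(C)C
F3 | step 15 | palladium dichloride chelate of 26 (written as its two components) | C=C1C(=O)O[C@H]2[C@H]1[C@@H](OCOC)[C@H](OC(C)=O)[C@@](C)(/C=C\OC(C)=O)[C@@H]2C(=C)C.Cl[Pd]Cl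
F4 | step 10 | O9 acrylate of 15 | C=C[C@@H](OCOC)[C@H](OC(=O)C=C)/C(C)=C/[C@H](OC(C)=O)C/C(C)=C/CO[Si](C)(C)C(C)(C)C
F5 | step 10 | 3-unsubstituted (5R,6R)-dihydropyranone | O=C1C=C[C@@H](OCOC)[C@H](O1)/C(C)=C/[C@H](OC(C)=O)C/C(C)=C/CO[Si](C)(C)C(C)(C)C
F6 | step 10 | 3-(hydroxymethyl) (5R,6R)-dihydropyranone | OCC1=C[C@@H](OCOC)[C@H](OC1=O)/C(C)=C/[C@H](OC(C)=O)C/C(C)=C/CO[Si](C)(C)C(C)(C)C
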